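The plan rests on disconnecting ring A across C8–C8a, C6–C7 and C4a–C8a, so that this arene is built last from a four-carbon vinylketene (from 3-methoxycyclobutenone) and the two alkyne carbons of a chiral methoxy enyne. One thermal operation should give ring A as a phenol with its pattern already correct: OH on C8a between the alkenyl chain on C8 and the single open carbon C4a, OCH3 on C5 and C7, ready for pyran closure. The precursor carries the finished ring B chromene, the S stereocentre and the E alkene; its hindered aryl–C bond is forged intramolecularly by an enantioselective O-allylation/Claisen relay.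

Key step: step 9

Labels: ring A is the chromene on the alkene carbon, ring B the chromene on the stereocentre; both use chromene numbering (O1, C2, C3, C4, C4a, C5 to C8, C8a).

Assumption: the enantiomer of the Trost ligand that gives the R ether 4 in step 2 is fixed by a first-run assignment of configuration; if the sense is opposite, the mirror-image ligand is used and nothing else changes.

Step 1
Reactants: 1 (E)-pent-3-en-2-ol (racemic)
Product: 2 methyl (E)-pent-3-en-2-yl carbonate (racemic)
Conditions: ClCO2Me (1.3 equiv), pyridine (2 equiv), CH2Cl2, 0 °C to rt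
Reagents that add atoms: methyl chloroformate, COC(=O)Cl
Why: Plain O-acylation of a secondary allylic alcohol installs the carbonate leaving group for allylpalladium chemistry, and the racemate is used on purpose because step 2 converges both enantiomers.

Step 2
Reactants: 2 methyl (E)-pent-3-en-2-yl carbonate (racemic), 3 3,5-dimethoxyphenol
Product: 4 1,3-dimethoxy-5-{[(2R,3E)-pent-3-en-2-yl]oxy}benzene
Conditions: Pd2(dba)3·CHCl3 (2.5 mol%, zerovalent palladium), N,N'-(trans-cyclohexane-1,2-diyl)bis[2-(diphenylphosphanyl)benzamide] (Trost ligand, single enantiomer, 7.5 mol%), CH2Cl2, rt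
Reagents that add atoms: none
Why: In this Tsuji–Trost asymmetric allylic etherification either enantiomer of 2 ionises to the same symmetric syn,syn-1,3-dimethylallyl palladium cation, the released methoxide deprotonates the phenol, and the chiral pocket of the ligand steers the phenoxide to one of the two enantiotopic allyl termini, which sets the R C–O stereocentre.

Step 3
Reactants: 4 1,3-dimethoxy-5-{[(2R,3E)-pent-3-en-2-yl]oxy}benzene
Product: 6 3,5-dimethoxy-2-[(2S,3E)-pent-3-en-2-yl]phenol, via dienone 5 (not isolated)
Conditions: Eu(fod)3, that is tris(6,6,7,7,8,8,8-heptafluoro-2,2-dimethyloctane-3,5-dionato)europium (10 mol%), CHCl3, 50 °C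
Reagents that add atoms: none
Why: In this Lewis-acid-accelerated aromatic Claisen rearrangement the chair [3,3] shift with the carbinol methyl pseudo-equatorial forms the aryl–C bond on the allyl face from which oxygen departs, so the R C–O centre is relayed to the S benzylic carbon with an E alkene, the two ortho carbons being equivalent, and dienone 5 enolises to the phenol.

Step 4
Reactants: 6 3,5-dimethoxy-2-[(2S,3E)-pent-3-en-2-yl]phenol, 7 3-methylbut-2-enal
Product: 9 5,7-dimethoxy-2,2-dimethyl-8-[(2S,3E)-pent-3-en-2-yl]-2H-chromene, via quinone methide 8 (not isolated)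
Conditions: ethylenediammonium diacetate (10 mol%), toluene, reflux
Reagents that add atoms: none
Why: In this known phenol–enal chromene annulation, amine-salt-mediated condensation at the only free ortho carbon gives ortho-quinone methide 8, whose oxa-6π electrocyclisation closes the ring B pyran without involving the stereocentre.

Step 5
Reactants: 9 5,7-dimethoxy-2,2-dimethyl-8-[(2S,3E)-pent-3-en-2-yl]-2H-chromene, 10 4,4,5,5-tetramethyl-2-vinyl-1,3,2-dioxaborolane
Product: 11 2-[(1E,3S)-3-(5,7-dimethoxy-2,2-dimethyl-2H-chromen-8-yl)but-1-en-1-yl]-4,4,5,5-tetramethyl-1,3,2-dioxaborolane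
Conditions: second-generation Hoveyda–Grubbs catalyst (5 mol%), 10 (3 equiv), 1,4-benzoquinone (10 mol%), CH2Cl2, 40 °C
Reagents that add atoms: none
Why: Olefin cross-metathesis exchanges the propenyl terminus for the boryl-substituted alkylidene with loss of propene, the bulky allylic and boryl groups favour the E alkenylboronate, and the hindered cyclic chromene alkene should remain a spectator.

Step 6
Reactants: 11 2-[(1E,3S)-3-(5,7-dimethoxy-2,2-dimethyl-2H-chromen-8-yl)but-1-en-1-yl]-4,4,5,5-tetramethyl-1,3,2-dioxaborolane
Product: 12 8-[(2S,3E)-4-iodobut-3-en-2-yl]-5,7-dimethoxy-2,2-dimethyl-2H-chromene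
Conditions: NaOH (3 M aq, 3 equiv), THF, 0 °C; then I2 (1.05 equiv), 0 °C, dark; Na2S2O3 quench
Reagents that add atoms: iodine, II
Why: Adding hydroxide before iodine is the known way to convert an E alkenylboronate into the E alkenyl iodide with retention of geometry, and the activated boronate should consume the single equivalent of iodine faster than the arene or the chromene alkene can.

Step 7
Reactants: 12 8-[(2S,3E)-4-iodobut-3-en-2-yl]-5,7-dimethoxy-2,2-dimethyl-2H-chromene, 13 2-chloro-1,1-dimethoxyethane
Product: 16 5,7-dimethoxy-8-[(2S,3E)-6-methoxyhex-3-en-5-yn-2-yl]-2,2-dimethyl-2H-chromene, via methoxyethynyllithium 14 (not isolated), via methoxyethynylzinc chloride 15 (not isolated)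
Conditions: 13 (2 equiv), LiNEt2 (6 equiv), THF, 0 °C; ZnCl2 (2.2 equiv), 0 °C; then 12, Pd(PPh3)4 (5 mol%, zerovalent palladium), rt; NaHCO3 work-up, Et3N-deactivated silica
Reagents that add atoms: none
Why: Double elimination and deprotonation of the chloroacetal give acetylide 14, transmetalation gives zinc reagent 15, and the Negishi coupling with the alkenyl iodide proceeds with retention of the E geometry under conditions that do not touch the stereocentre.

Step 8
Reactants: 17 3-ethoxycyclobut-2-en-1-one
Product: 18 3-methoxycyclobut-2-en-1-one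
Conditions: dry MeOH (solvent), camphorsulfonic acid (1 mol%), 3 Å molecular sieves, rt; evaporate and repeat once
Reagents that add atoms: methanol, CO
Why: Acid-catalysed alkoxy exchange of a vinylogous ester (addition of methanol at C3, loss of ethanol) is driven to completion by the solvent excess.

Step 9
Reactants: 16 5,7-dimethoxy-8-[(2S,3E)-6-methoxyhex-3-en-5-yn-2-yl]-2,2-dimethyl-2H-chromene, 18 3-methoxycyclobut-2-en-1-one
Product: 23 2-[(1E,3S)-3-(5,7-dimethoxy-2,2-dimethyl-2H-chromen-8-yl)but-1-en-1-yl]-3,5-dimethoxyphenol, via vinylketene 19 (not isolated), via cyclobutenone adduct 20 (not isolated), via dienylketene 21 (not isolated), via cyclohexadienone 22 (not isolated)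
Conditions: 18 (1.5 equiv), toluene (0.3 M), sealed tube, argon, 80 °C, then 110 °C if needed; then K2CO3, MeOH, rt
Reagents that add atoms: none
Why: Thermal 4π-electrocyclic opening of 18 gives vinylketene 19, which adds [2+2] to the ynol ether so that the chain-bearing alkyne carbon bonds to the ketene carbonyl carbon (C8–C8a) and the methoxy-bearing carbon to the ketene CH (C6–C7); 4π opening of adduct 20 gives dienylketene 21, whose 6π electrocyclisation re-forms C4a–C8a, and dienone 22 enolises to phenol 23. The closest known reaction type is the Danheiser benzannulation of cyclobutenones with alkynyl ethers, applied here to a 3-alkoxycyclobutenone and a conjugated enyne ether. Ring A is closed by the thermal disrotatory 6π-electrocyclic closure of the ketene-terminated triene, followed by tautomerisation. No stereocentre is formed, and the S centre lies outside the reacting π system under neutral thermal conditions, so it should be retained. The step needs regioselectivity in the ketene–alkyne [2+2], which the polarisation of the ynol ether secures (its chain-bearing carbon is the nucleophile and the ketene carbonyl carbon the electrophile), and chemoselectivity for the alkyne over the two alkenes, which its much higher nucleophilicity secures. A methyl ynol ether cannot fragment by retro-ene loss of an alkene, which should let it survive the heating, and the carbonate–methanol treatment returns any phenol that was acylated by surplus ketene.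

Step 10
Reactants: 23 2-[(1E,3S)-3-(5,7-dimethoxy-2,2-dimethyl-2H-chromen-8-yl)but-1-en-1-yl]-3,5-dimethoxyphenol, 7 3-methylbut-2-enal
Product: 25 8-[(1E,3S)-3-(5,7-dimethoxy-2,2-dimethyl-2H-chromen-8-yl)but-1-en-1-yl]-5,7-dimethoxy-2,2-dimethyl-2H-chromene, via quinone methide 24 (not isolated)
Conditions: ethylenediammonium diacetate (20 mol%), toluene, reflux
Reagents that add atoms: none
Why: The same phenol–enal annulation as in step 4 closes the ring A pyran at C4a, the only free ortho carbon of the new phenol, through quinone methide 24 and oxa-6π electrocyclisation.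

Compound list

1 | (E)-pent-3-en-2-ol, racemic | C/C=C/C(C)O | starting material
2 | methyl (E)-pent-3-en-2-yl carbonate, racemic | C/C=C/C(C)OC(=O)OC | intermediate
3 | 3,5-dimethoxyphenol | COc1cc(O)cc(OC)c1 | starting material
4 | 1,3-dimethoxy-5-{[(2R,3E)-pent-3-en-2-yl]oxy}benzene | C/C=C/[C@@H](C)Oc1cc(OC)cc(OC)c1 | intermediate
5 | 3,5-dimethoxy-6-[(2S,3E)-pent-3-en-2-yl]cyclohexa-2,4-dien-1-one (ring C6 configuration not assigned, lost on enolisation) | C/C=C/[C@H](C)C1C(=O)C=C(OC)C=C1OC | intermediate
6 | 3,5-dimethoxy-2-[(2S,3E)-pent-3-en-2-yl]phenol | C/C=C/[C@H](C)c1c(O)cc(OC)cc1OC | intermediate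
7 | 3-methylbut-2-enal | CC(C)=CC=O | starting material
8 | 3,5-dimethoxy-6-(3-methylbut-2-en-1-ylidene)-2-[(2S,3E)-pent-3-en-2-yl]cyclohexa-2,4-dien-1-one | C/C=C/[C@H](C)C1=C(OC)C=C(OC)C(=CC=C(C)C)C1=O | intermediate
9 | 5,7-dimethoxy-2,2-dimethyl-8-[(2S,3E)-pent-3-en-2-yl]-2H-chromene | C/C=C/[C@H](C)c1c(OC)cc(OC)c2c1OC(C)(C)C=C2 | intermediate
10 | 4,4,5,5-tetramethyl-2-vinyl-1,3,2-dioxaborolane | C=CB1OC(C)(C)C(C)(C)O1 | starting material
11 | 2-[(1E,3S)-3-(5,7-dimethoxy-2,2-dimethyl-2H-chromen-8-yl)but-1-en-1-yl]-4,4,5,5-tetramethyl-1,3,2-dioxaborolane | CC1(C)OB(/C=C/[C@H](C)c2c(OC)cc(OC)c3c2OC(C)(C)C=C3)OC1(C)C | intermediate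
12 | 8-[(2S,3E)-4-iodobut-3-en-2-yl]-5,7-dimethoxy-2,2-dimethyl-2H-chromene | I/C=C/[C@H](C)c1c(OC)cc(OC)c2c1OC(C)(C)C=C2 | intermediate
13 | 2-chloro-1,1-dimethoxyethane | COC(OC)CCl | starting material
14 | (methoxyethynyl)lithium | [Li]C#COC | intermediate
15 | chloro(methoxyethynyl)zinc | COC#C[Zn]Cl | intermediate
16 | 5,7-dimethoxy-8-[(2S,3E)-6-methoxyhex-3-en-5-yn-2-yl]-2,2-dimethyl-2H-chromene | COC#C/C=C/[C@H](C)c1c(OC)cc(OC)c2c1OC(C)(C)C=C2 | intermediate
17 | 3-ethoxycyclobut-2-en-1-one | CCOC1=CC(=O)C1 | starting material
18 | 3-methoxycyclobut-2-en-1-one | COC1=CC(=O)C1 | intermediate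
19 | 3-methoxybuta-1,3-dien-1-one | C=C(OC)C=C=O | intermediate
20 | 2-[(1E,3S)-3-(5,7-dimethoxy-2,2-dimethyl-2H-chromen-8-yl)but-1-en-1-yl]-3-methoxy-4-(1-methoxyethenyl)cyclobut-2-en-1-one (both C4 epimers) | COC(=C)C1C(=O)C(/C=C/[C@H](C)c2c(OC)cc(OC)c3c2OC(C)(C)C=C3)=C1OC | intermediate
21 | (3E)-2-[(1E,3S)-3-(5,7-dimethoxy-2,2-dimethyl-2H-chromen-8-yl)but-1-en-1-yl]-3,5-dimethoxyhexa-1,3,5-trien-1-one | O=C=C(/C=C/[C@H](C)c1c(OC)cc(OC)c2c1OC(C)(C)C=C2)/C(OC)=C\C(OC)=C | intermediate
22 | 2-[(1E,3S)-3-(5,7-dimethoxy-2,2-dimethyl-2H-chromen-8-yl)but-1-en-1-yl]-3,5-dimethoxycyclohexa-2,4-dien-1-one | O=C1CC(OC)=CC(OC)=C1/C=C/[C@H](C)c1c(OC)cc(OC)c2c1OC(C)(C)C=C2 | intermediate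
23 | 2-[(1E,3S)-3-(5,7-dimethoxy-2,2-dimethyl-2H-chromen-8-yl)but-1-en-1-yl]-3,5-dimethoxyphenol | COc1cc(OC)c(/C=C/[C@H](C)c2c(OC)cc(OC)c3c2OC(C)(C)C=C3)c(O)c1 | intermediate
24 | 2-[(1E,3S)-3-(5,7-dimethoxy-2,2-dimethyl-2H-chromen-8-yl)but-1-en-1-yl]-3,5-dimethoxy-6-(3-methylbut-2-en-1-ylidene)cyclohexa-2,4-dien-1-one | O=C1C(/C=C/[C@H](C)c2c(OC)cc(OC)c3c2OC(C)(C)C=C3)=C(OC)C=C(OC)C1=CC=C(C)C | intermediate
25 | 8-[(1E,3S)-3-(5,7-dimethoxy-2,2-dimethyl-2H-chromen-8-yl)but-1-en-1-yl]-5,7-dimethoxy-2,2-dimethyl-2H-chromene | COc1cc(OC)c(/C=C/[C@H](C)c2c(OC)cc(OC)c3c2OC(C)(C)C=C3)c2c1C=CC(C)(C)O2 | target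

Total step count: 10. Longest linear sequence: 9 steps (steps 1 to 7, then 9 and 10); step 8 is a one-step side branch.

Steps most likely to fail

Step 9, the benzannulation. The donor-substituted cyclobutenone may open only at temperatures at which the enyne ether oligomerises, or ketene 19 may dimerise faster than the alkyne traps it. The fallback sets out from 16 and makes the same ketene at room temperature by 1,4-dehydrochlorination instead of electrocyclic ring opening. (E)-3-Methoxybut-2-enoyl chloride F1 is prepared from the commercial acid with (COCl)2 and catalytic DMF in CH2Cl2. F1 and Et3N are then added slowly to 16 in toluene at 20 °C, so that 19 is trapped as adduct 20 as it forms. Warming to about 70 °C should complete the ring opening, electrocyclisation and enolisation, and the route is rejoined at phenol 23.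

Step 6, the iododeboronation. Electrophilic iodine may substitute the free C6 position of the trialkoxy arene or add across the chromene C3=C4 bond in competition with the boronate. The fallback sets out from 9 and uses neither boron nor iodine. Stereoretentive cross-metathesis of the E propenyl group with (E)-1,2-dichloroethene, catalysed by the molybdenum monoaryloxide pyrrolide alkylidene Mo(NC6F5)(CHCMe2Ph)(NC4H4)(OC6H3-2,6-(C6H2-2,4,6-Et3)2) in benzene at 22 °C, should give 8-[(2S,3E)-4-chlorobut-3-en-2-yl]-5,7-dimethoxy-2,2-dimethyl-2H-chromene F2. This alkenyl chloride is coupled with zinc reagent 15 (generated as in step 7) under Pd(P(t-Bu)3)2 (zerovalent palladium) in THF at 50 °C, and the route is rejoined at enyne 16.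

Step 7, the Negishi coupling. The acetylide and zinc reagent are generated in a basic, salt-rich mixture and may form incompletely or degrade the iodide, and the acid-labile enyne ether may hydrate during aqueous work-up. The fallback sets out from 12 and delivers the alkynyl group from an isolated, purified reagent. Acetylide 14 is quenched with Bu3SnCl and the product distilled to give tributyl(methoxyethynyl)stannane F3. Stille coupling of F3 with 12 (Pd2(dba)3, zerovalent palladium, AsPh3, THF, 50 °C) runs under neutral conditions free of amide base, and a non-aqueous work-up by filtration through basic alumina rejoins the route at enyne 16.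

Further compounds

F1 | step 9 | (E)-3-methoxybut-2-enoyl chloride | CO/C(C)=C/C(Cl)=O
F2 | step 6 | 8-[(2S,3E)-4-chlorobut-3-en-2-yl]-5,7-dimethoxy-2,2-dimethyl-2H-chromene | Cl/C=C/[C@H](C)c1c(OC)cc(OC)c2c1OC(C)(C)C=C2
F3 | step 7 | tributyl(methoxyethynyl)stannane | CCCC[Sn](CCCC)(CCCC)C#COC
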